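**Retrosynthetic overview**
1. Target 11 is read as the all-cis (2R,3R,4R) oxolane. Its C3 and C4 centres come from one syn-hydrogenation of the tetrasubstituted C3=C4 bond of 2,5-dihydrofuran 10, on the face anti to the C2 aryl group.
2. 10 comes from enal 9 by 1,2-reduction.
3. 9 comes from hydroxy ketone 5 and cinnamaldehyde 6 by one amine-catalysed oxa-Michael/aldol condensation. This forms O1–C2 and C3–C4, the C2 stereocentre, and the only new ring (the oxygen five-ring).
4. 5 comes from arylacetyl chloride 1 by one-carbon homologation. Both benzene rings are bought.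

Assumption: 1, 2 and 6 (pure E isomer) are catalogue chemicals.

Note on descriptors: the spatial arrangement at C2 is the same throughout; the label reads R in 7 and 8, S in 9 and 10, and R in 11 only because CIP priorities change.

**Step 1**
Reactants: 1 (3,4-dimethoxyphenyl)acetyl chloride; 2 tris(trimethylsilyloxy)ethylene
Product: 5 1-(3,4-dimethoxyphenyl)-3-hydroxypropan-2-one, via silyl keto ester 3 (not isolated), via keto acid 4 (not isolated)
Conditions: 2 (2.2 equiv), neat, 95 °C, 4 h; then 0.6 M HCl, dioxane–H2O, 85 °C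
Reagents that add atoms: tris(trimethylsilyloxy)ethylene (compound 2), C[Si](C)(C)OC=C(O[Si](C)(C)C)O[Si](C)(C)C
Why: The acid chloride C-acylates the electron-rich ketene silyl acetal at its CH carbon (Mukaiyama-type acylation), and aqueous acid desilylates 3 to β-keto acid 4, which decarboxylates to the hydroxymethyl ketone; no stereocentre is involved.

**Step 2**
Reactants: 5 1-(3,4-dimethoxyphenyl)-3-hydroxypropan-2-one; 6 (2E)-3-(3,4,5-trimethoxyphenyl)prop-2-enal
Product: 9 (2S)-4-(3,4-dimethoxybenzyl)-2-(3,4,5-trimethoxyphenyl)-2,5-dihydrofuran-3-carbaldehyde, via oxa-Michael adduct 7 (not isolated), via aldol 8 (not isolated)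
Conditions: (R)-2-[diphenyl(trimethylsilyloxy)methyl]pyrrolidine (20 mol %), PhCO2H (20 mol %), 5 (1.5 equiv), CHCl3, 4 Å MS, rt, then 40 °C until 8 is consumed
Reagents that add atoms: none
Why: Proposed new method: the (R)-amine converts 6 into an E-iminium ion whose Si face at C-β is shielded by the CPh2(OSiMe3) group, so the primary hydroxyl of 5 adds to the Re face and sets C2 (R in 7); the enamine so formed attacks the tethered ketone in a 5-exo aldol to give 8, and E1cB loss of water through the enamine/iminium of 8 removes the C3 and C4 centres and makes the reversible oxa-Michael step irreversible; the closest known reaction types are the amine-catalysed domino oxa-Michael/aldol condensation of salicylaldehydes with enals (2H-chromene-3-carbaldehydes) and the oxa-Michael/aldol cascade of dihydroxyacetone with enals under the same catalysts.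

**Step 3**
Reactants: 9 (2S)-4-(3,4-dimethoxybenzyl)-2-(3,4,5-trimethoxyphenyl)-2,5-dihydrofuran-3-carbaldehyde
Product: 10 [(2S)-4-(3,4-dimethoxybenzyl)-2-(3,4,5-trimethoxyphenyl)-2,5-dihydrofuran-3-yl]methanol
Conditions: NaBH4, CeCl3·7H2O, MeOH, −20 °C (best run on freshly prepared 9)
Reagents that add atoms: none
Why: Luche reduction gives clean 1,2-reduction of the enal to the allylic alcohol without touching the tetrasubstituted C=C bond or the allylic/benzylic C2–O bond, and C2 is not affected.

**Step 4**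
Reactants: 10 [(2S)-4-(3,4-dimethoxybenzyl)-2-(3,4,5-trimethoxyphenyl)-2,5-dihydrofuran-3-yl]methanol
Product: 11 [(2R,3R,4R)-4-(3,4-dimethoxybenzyl)-2-(3,4,5-trimethoxyphenyl)tetrahydrofuran-3-yl]methanol
Conditions: [Ir(cod)(PCy3)(py)]PF6 (10 mol %), H2 (1 atm), CH2Cl2, rt
Reagents that add atoms: none
Why: Hydroxyl-directed homogeneous hydrogenation (Crabtree–Stork type, reliable for tetrasubstituted allylic alcohols): the CH2OH group holds the cationic iridium centre, which can only bind the alkene face anti to the C2 aryl group, so both hydrogens add syn from that face and CH2OH (C3) and benzyl (C4) end up cis to each other and to the aryl group, without hydrogenolysis of the benzylic ether.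

**Compound list**
1 | (3,4-dimethoxyphenyl)acetyl chloride | COc1ccc(CC(Cl)=O)cc1OC | starting material
2 | tris(trimethylsilyloxy)ethylene | C[Si](C)(C)OC=C(O[Si](C)(C)C)O[Si](C)(C)C | starting material
3 | trimethylsilyl 4-(3,4-dimethoxyphenyl)-3-oxo-2-(trimethylsilyloxy)butanoate (racemic, not isolated) | COc1ccc(CC(=O)C(O[Si](C)(C)C)C(=O)O[Si](C)(C)C)cc1OC | intermediate
4 | 4-(3,4-dimethoxyphenyl)-2-hydroxy-3-oxobutanoic acid (racemic, not isolated) | COc1ccc(CC(=O)C(O)C(O)=O)cc1OC | intermediate
5 | 1-(3,4-dimethoxyphenyl)-3-hydroxypropan-2-one | COc1ccc(CC(=O)CO)cc1OC | intermediate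
6 | (2E)-3-(3,4,5-trimethoxyphenyl)prop-2-enal | COc1cc(/C=C/C=O)cc(OC)c1OC | starting material
7 | (3R)-3-[3-(3,4-dimethoxyphenyl)-2-oxopropoxy]-3-(3,4,5-trimethoxyphenyl)propanal (not isolated) | O=CC[C@@H](OCC(=O)Cc1ccc(OC)c(OC)c1)c1cc(OC)c(OC)c(OC)c1 | intermediate
8 | (2R)-4-(3,4-dimethoxybenzyl)-4-hydroxy-2-(3,4,5-trimethoxyphenyl)tetrahydrofuran-3-carbaldehyde, mixture at C3/C4 (not isolated) | O=CC1[C@H](c2cc(OC)c(OC)c(OC)c2)OCC1(O)Cc1ccc(OC)c(OC)c1 | intermediate
9 | (2S)-4-(3,4-dimethoxybenzyl)-2-(3,4,5-trimethoxyphenyl)-2,5-dihydrofuran-3-carbaldehyde | O=CC1=C(Cc2ccc(OC)c(OC)c2)CO[C@H]1c1cc(OC)c(OC)c(OC)c1 | intermediate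
10 | [(2S)-4-(3,4-dimethoxybenzyl)-2-(3,4,5-trimethoxyphenyl)-2,5-dihydrofuran-3-yl]methanol | OCC1=C(Cc2ccc(OC)c(OC)c2)CO[C@H]1c1cc(OC)c(OC)c(OC)c1 | intermediate
11 | [(2R,3R,4R)-4-(3,4-dimethoxybenzyl)-2-(3,4,5-trimethoxyphenyl)tetrahydrofuran-3-yl]methanol (all-cis) | COc1ccc(C[C@H]2CO[C@@H](c3cc(OC)c(OC)c(OC)c3)[C@H]2CO)cc1OC | target

**Totals**
Total step count: 4. Longest linear sequence: 4 steps (1 → 5 → 9 → 10 → 11).

**Steps most likely to fail, with fallbacks**

Step 2 is the main risk. The intermolecular oxa-Michael addition of an aliphatic hydroxyl group may be too slow or too reversible, or the ee too low. The fallback makes the C2–O bond and the C2 centre by classical reactions and leaves only the ring closure to amine catalysis. It sets out from 5 and rejoins at 9.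
- Methylenation of 5 with Ph3P=CH2 (2.2 equiv, THF) gives 2-(3,4-dimethoxybenzyl)prop-2-en-1-ol F1, in which the alkene masks the ketone.
- CBr4/PPh3 converts it into 4-[2-(bromomethyl)prop-2-en-1-yl]-1,2-dimethoxybenzene F2.
- Separately, 3,4,5-trimethoxybenzaldehyde is allylated with (+)-B-allyldiisopinocampheylborane (Et2O, −78 °C; NaOH/H2O2 work-up) to give (1R)-1-(3,4,5-trimethoxyphenyl)but-3-en-1-ol F3.
- Williamson etherification of F3 with F2 (NaH, Bu4NI cat., THF) gives 5-[(1R)-1-{[2-(3,4-dimethoxybenzyl)prop-2-en-1-yl]oxy}but-3-en-1-yl]-1,2,3-trimethoxybenzene F4.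
- Double oxidative cleavage of both C=CH2 groups (OsO4 cat., NaIO4, 2,6-lutidine, dioxane–H2O) unmasks ketone and aldehyde together and gives 7 as an isolated compound.
- The same (R)-amine/PhCO2H system then cyclises and dehydrates 7 to 9. A retro-oxa-Michael leak is then corrected by the chiral catalyst, not turned into racemate.

Step 4 is the second risk. The cationic iridium hydride could ionise the allylic/benzylic C2–O bond or dehydrate 10 towards a furan, or the arenes could deactivate the catalyst. The fallback removes the directing group and relies on steric control alone on a metal surface. It sets out from 10 and rejoins at 11.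
- TBSCl/imidazole (DMF) gives tert-butyl{[(2S)-4-(3,4-dimethoxybenzyl)-2-(3,4,5-trimethoxyphenyl)-2,5-dihydrofuran-3-yl]methoxy}dimethylsilane F5.
- Hydrogenation over Rh/Al2O3 (5 wt % Rh, H2 50 bar, EtOAc) adds H2 syn from the face opposite the C2 aryl group and gives the all-cis tert-butyl{[(2R,3R,4R)-4-(3,4-dimethoxybenzyl)-2-(3,4,5-trimethoxyphenyl)tetrahydrofuran-3-yl]methoxy}dimethylsilane F6.
- Bu4NF (THF) then gives 11.

Step 1 is the third risk. The arylacetyl chloride may self-condense through its ketene at 95 °C, or the α-ketol may suffer in hot acid. The fallback replaces the acylation/decarboxylation by acyl-anion umpolung. It sets out from 1 and rejoins at 5.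
- Reduction of 1 with LiAlH(OtBu)3 (THF, −78 °C) gives (3,4-dimethoxyphenyl)acetaldehyde F7.
- Carbene-catalysed cross-acyloin coupling of F7 with paraformaldehyde (3-benzyl-5-(2-hydroxyethyl)-4-methylthiazolium chloride 10 mol %, Et3N, EtOH, 60 °C) hydroxymethylates the acyl carbon and gives 5.

**Further compounds**
F1 | step 2 | 2-(3,4-dimethoxybenzyl)prop-2-en-1-ol | COc1ccc(CC(=C)CO)cc1OC
F2 | step 2 | 4-[2-(bromomethyl)prop-2-en-1-yl]-1,2-dimethoxybenzene | COc1ccc(CC(=C)CBr)cc1OC
F3 | step 2 | (1R)-1-(3,4,5-trimethoxyphenyl)but-3-en-1-ol | C=CC[C@@H](O)c1cc(OC)c(OC)c(OC)c1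
F4 | step 2 | 5-[(1R)-1-{[2-(3,4-dimethoxybenzyl)prop-2-en-1-yl]oxy}but-3-en-1-yl]-1,2,3-trimethoxybenzene | C=CC[C@@H](OCC(=C)Cc1ccc(OC)c(OC)c1)c1cc(OC)c(OC)c(OC)c1
F5 | step 4 | tert-butyl{[(2S)-4-(3,4-dimethoxybenzyl)-2-(3,4,5-trimethoxyphenyl)-2,5-dihydrofuran-3-yl]methoxy}dimethylsilane | CC(C)(C)[Si](C)(C)OCC1=C(Cc2ccc(OC)c(OC)c2)CO[C@H]1c1cc(OC)c(OC)c(OC)c1
F6 | step 4 | tert-butyl{[(2R,3R,4R)-4-(3,4-dimethoxybenzyl)-2-(3,4,5-trimethoxyphenyl)tetrahydrofuran-3-yl]methoxy}dimethylsilane | COc1ccc(C[C@H]2CO[C@@H](c3cc(OC)c(OC)c(OC)c3)[C@H]2CO[Si](C)(C)C(C)(C)C)cc1OC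
F7 | step 1 | (3,4-dimethoxyphenyl)acetaldehyde | COc1ccc(CC=O)cc1OC
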